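**The charge.** The third reagent is the one to watch in these flasks. We ask how much of the finished material is target in four vessels.

| setting | north-west | north-east | west | south-west |
|---|---|---|---|---|
| substrate | 0.014 M | 0.014 M | 0.014 M | 0.014 M |
| partner | 0.950 equiv (fed, over 40.0 min) | 0.950 equiv | 0.950 equiv | 0.950 equiv |
| second reagent | 1.10 equiv | 1.10 equiv | 1.10 equiv | 1.10 equiv |
| third reagent | 0.600 equiv | 0.600 equiv | 0.600 equiv | 0.600 equiv |
| time | 80 min | 80 min |  |  |
| remark | a stirred flask in which partner is dosed at a steady rate over 40.0 min without added volume, worked up at 80 min | a closed flask charged with all of it at once and left for 80 min | one stirred flow tank at steady state, fed with the mixture as stated, mean residence time 80 min | one stirred flow tank at steady state, fed with the mixture as stated, mean residence time 800 min |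

    substrate + partner → intermediate A (k1 = 0.12 M⁻¹ s⁻¹)
    second reagent + intermediate A → intermediate B (k2 = 0.096 M⁻¹ s⁻¹)
    third reagent + intermediate B → target (k3 = 2.1 M⁻¹ s⁻¹)
    substrate + second reagent → side product (k4 = 0.0022 M⁻¹ s⁻¹)
    third reagent + target → over-reaction product (k5 = 0.65 M⁻¹ s⁻¹)

- the stated concentrations are those of everything mixed, before any reaction; amounts are the same in each set-up
- the feed brings no volume worth counting
- run time (north-west): 80 min

1. the set-up with the highest share of target in all that became target or side product or over-reaction product, at the outlet or at the end ("none" if the first two lie within 2 percentage points) (north-west / north-east / west / south-west / none)
2. share of target in all that became target or side product or over-reaction product, at the outlet or at the end, north-west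
3. share of target in all that became target or side product or over-reaction product, at the outlet or at the end, north-east
4. share of target in all that became target or side product or over-reaction product, at the outlet or at the end, west
5. share of target in all that became target or side product or over-reaction product, at the outlet or at the end, south-west

**Times first.** We turn the constants into half-lives, each step alone at the charged amounts of north-east. Intermediate B lasts 0.65 min against third reagent and target 2.1 min. Substrate needs 7.2 min in the first step and intermediate A 7.8 min in the second. So, at the charged amounts, intermediate B goes by step 3 faster than intermediate A goes by step 2. Target can be attacked well within the run. The side route is slower, at 5.7 h.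

**The budget.** Third reagent is the limiting reagent by charge, 0.600 equiv against 0.950 equiv of partner. We carry one quantity, the third-reagent budget: the charged third reagent in percent of the substrate, 60.0 %. A target costs one unit. An over-reaction product costs two, since it is a target that took a further third reagent. When the third reagent in a flask reads zero, target is therefore the budget less two units per over-reaction product.

**Two flasks.** North-west and north-east differ in one thing: partner is dosed over 40.0 min or charged at once. In north-west, we reckon, intermediate B arrives slowly while third reagent waits. Early target then meets third reagent with little intermediate B beside it, and more of the budget goes at the double price. So we expect north-west below north-east. For the tanks we commit to no figure.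

**The forecast.** It gave 36 % for north-west, 43 % for north-east, 48 % for west and 65 % for south-west, with south-west best, holding that “the long-residence tank holds it near zero, which favours target”. Its order of the two batch flasks matches ours.

**The result.** The simulation gives 30.0 % for north-west, 37.9 % for north-east, 49.2 % for west and 64.7 % for south-west, so south-west is best. The forecast has the best set-up right, and both tanks within tolerance. Its 36 % for north-west is what a flask charged at once gives.

**Budget spent.** The main reason for south-west's share is the wearing away of third reagent: in the run where third reagent does not wear away, south-west reads 0.362 % instead of 64.7 %. In north-west third reagent stands at 0 % at 80.0 min, so the budget less two units per over-reaction product, 23.6 %, leaves 12.8 %; target reads 12.7 %. The neighbour with 0.056 M of substrate has the same budget and also ends with 0 % third reagent. Its over-reaction product of 26.1 % leaves 7.80 %, and its target reads 7.83 %.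

All constants are those of an exercise; no experiment stands behind them.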